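**Remarks on the chemistry (assumptions)**

- Locants: unprimed/primed for flavone unit 1 (the 5-hydroxy-7-methoxy unit), double-primed for flavone unit 2 (the 5,7-dihydroxy unit), triple-primed for the para-phenylene ring B of unit 2.
- A structure check found nothing to correct: 13 and 16 differ only by the atoms of the new pyranone, and 16 differs from 17 only by the 4'-O-benzyl and 5-O-methyl groups.
- The aldehyde-to-phenol oxidation is run as a peracid Baeyer–Villiger oxidation with formate cleavage, because the aldehyde has no free ortho or para hydroxyl and an alkaline Dakin reaction proper does not apply.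
- 4-(Benzyloxy)benzoyl chloride (7) is assumed to be purchasable; otherwise it is made from 4-(benzyloxy)benzoic acid with oxalyl chloride just before use.

## Structural features

Isocryptomerin is a C–O–C biflavone. Two 2-aryl-4H-chromen-4-one units are joined by one diaryl ether oxygen that links C6 of ring A of unit 1 to C4''' of the para-phenylene ring B of unit 2. Unit 1 carries 5-OH, 7-OMe and 4'-OH; unit 2 carries 5''-OH and 7''-OH, so one of five phenolic oxygens is methylated and it sits next to the ether oxygen. There is no stereocentre, so every selectivity question is one of regiochemistry or chemoselectivity. The fragile elements are the free polyphenols, the γ-pyrone rings (opened by hot alkali) and the 5-hydroxy-6-aryloxy pattern of unit 1. Hot protic acid could reopen ring C of unit 1 and reclose it onto the 5-oxygen (Wessely–Moser rearrangement), which would move the ether from C6 to C8. The real difficulty is ring A of unit 1: C6 bears the ether oxygen between oxygens at C5 and C7, so the ether is hindered and its two neighbours must end up different (OH versus OMe). The key step exploits ring A of unit 2 (C4a'', C5''–C8'', C8a'' with O1'', 5''-O and 7''-O), which is a phloroglucinol residue with local threefold symmetry. C4a''–C4'' and O1''–C2'' can therefore be formed on the unprotected triol without any regiochemical choice.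

## Logic of the disconnections

17 to 16: the 4'-O–benzyl and 5-O–methyl bonds are added in the retro sense. The benzyl group keeps the 4'-oxygen from being acylated in the key step; the 5-O-methyl group keeps the 5-oxygen from taking part in ring reopening during the hot steps. The forward step must cleave two ethers in one operation, spare the 7-O-methyl group and not benzylate the electron-rich ring A of unit 2.

16 to 13 + 14: C4a''–C4'' and O1''–C2'' are cut. Ring A of unit 2 is then the carbon skeleton of 14 with all three oxygens in place, and the rest is a β-keto ester. This removes half a flavone as a commercial symmetric triol, needs no protecting group on unit 2, and forms one ring and two bonds in a single operation. The forward step must give the chromone and not the coumarin, and 13 must have no free hydroxyl and must tolerate the heat.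

13 to 11 (through 12) and 11 to 10: the C2''–C3'' bond between the ketone carbon and the methylene is cut, followed by the acid-to-methyl-ester interconversion. A magnesium malonate half-ester is chosen as the two-carbon donor because it acylates under near-neutral conditions, whereas strong ester enolates could attack the γ-pyrone of unit 1. The demand is an ester hydrolysis mild enough to leave ring C of unit 1 closed.

10 to 9, and 9 (through 8) to 6 + 7: O1–C2 is cut (cyclodehydration), then C2–C3 (oxygen-to-carbon aroyl shift), then the ester C–O bond between the phenol oxygen of 6 and the carbonyl of 7. The only hydroxyl of 6 is the future O1 and both flanking oxygens are already methyl ethers, so ring closure has one possible direction. Ring B of unit 1 is split off as commercial 7. The base for the shift must not saponify or condense at the methyl ester on the para-phenylene ring.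

6 to 5: the C4a–C4 aryl–acetyl bond is cut. The two positions ortho to the hydroxyl of 5 are equivalent by symmetry and are the only free positions on the electron-rich ring, while the benzoate ring is deactivated. The Lewis acid must leave the methyl ethers and the ester intact.

5 to 3 (through 4): the C8a–O1 oxygen is exchanged for a formyl carbon. The formyl group acts as a masked hydroxyl and is the reason the 1,2,3,5-oxygenation pattern can be bought as 1. The forward oxidation needs aryl migration, not hydride migration, in the Criegee intermediate.

3 to 1 + 2: the O–C4''' diaryl ether bond is cut on the side of the electron-poor ring, para to the ester that later becomes C2''. Both pieces are commercial and the hindered oxygen is placed on the nucleophile. The demand is that a hindered, deactivated phenoxide attack a moderately activated fluoroarene while the ester survives.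

## Other disconnections considered

Alternative 1: The cut runs through the para-phenylene ring at C3'''–C4''' and C5'''–C6''', so that this ring is grown on an oxygen already attached to ring A of unit 1. In the forward sense the aryl ethynyl ether 5-(benzyloxy)-2-(ethynyloxy)-1,3-dimethoxybenzene A1 would add across C3 and C6 of methyl coumalate A2 in an inverse-demand [4+2] cycloaddition. The bridged lactone would then lose CO2 and aromatise to methyl 4-[4-(benzyloxy)-2,6-dimethoxyphenoxy]benzoate A3.
- In favour: the nucleophilic terminal carbon of the ynol ether should bond to the electrophilic C6 of A2, which places the ester para to the oxygen. No substitution at a hindered, deactivated phenoxide is needed; on this point the alternative is the better of the two, since step 1 of the chosen plan rests on exactly such a substitution.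
- Against: A1 would have to be made from the O-benzylated phenol through a dichlorovinyl ether and a base-induced elimination, and it is sensitive to hydration. A3 is only the O-benzyl ether of 5, so a deprotection would follow. The sequence would take about five operations for what steps 1 and 2 do in two.
- Comparison: structurally it answers only the diaryl ether and leaves both pyranones to be built as in the chosen plan. Mechanistically it is a well-behaved pericyclic process. On step economy it is clearly the longer route.

Alternative 2: The cut is made at C2–C3 and C2''–C3'' at once. A bis(aryl ester), 2-acetyl-3,5-bis(benzyloxy)phenyl 4-(3-acetyl-4-{[4-(benzyloxy)benzoyl]oxy}-2,6-dimethoxyphenoxy)benzoate A5, would be assembled from 6-type material and the protected acetophenone 1-[2,4-bis(benzyloxy)-6-hydroxyphenyl]ethan-1-one A4. Excess KOH in pyridine would then effect two oxygen-to-carbon aroyl shifts to the bis(1,3-diketone) A6, and a later double cyclodehydration would close both pyranones.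
- In favour: each shift is intramolecular through a six-membered transition state; no step runs above about 100 °C; the chromone-versus-coumarin question never arises. On these two points the alternative is the better; in reliability of the individual bond formation it is the equal of the chosen plan, which uses the same shift once in step 4.
- Against: unit 2 must arrive protected as A4, which adds protection steps and two more benzyl ethers to remove at the end. A5 needs the benzoic acid of the para-phenylene ring free while the phenol of unit 1 is already an aryl ester, so an orthogonal ester would be required; a methyl ester cannot be saponified beside an aryl ester. Two different aryl esters and two enolisable ketones in one molecule, under hydroxide, invite crossed acyl transfer and ester hydrolysis.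
- Comparison: the step count would be the same or one to two steps higher, and protecting-group economy is poorer than with bare 14.

Alternative 3: The cut is C8a–O1 of unit 1. A 1,3-diketone without the ortho oxygen, methyl 4-(3-{3-[4-(benzyloxy)phenyl]-3-oxopropanoyl}-2,6-dimethoxyphenoxy)benzoate A7, would be treated with Pd(OAc)2 (divalent palladium) and PhI(OAc)2. The C4 ketone would direct palladation of C8a–H, oxidation would give a tetravalent palladium intermediate, and C–O reductive elimination with the enol oxygen on C2 would close the pyranone. The product would be methyl 4-({2-[4-(benzyloxy)phenyl]-5,7-dimethoxy-4-oxo-4H-chromen-6-yl}oxy)benzoate A8, identical with 10.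
- In favour: the aldehyde-to-phenol oxidation of step 2 would be unnecessary, since the arene for A7 could come from a phenol without the para substituent. The other position ortho to the ketone is blocked by the 5-methoxy group, so the site of palladation is unambiguous. The route to 10 could be as short as steps 1 to 5 or one step shorter; on step economy it is the equal or the better.
- Against: the enolised 1,3-diketone is an acetylacetonate-type chelating ligand and would be expected to bind divalent palladium and suppress C–H activation. PhI(OAc)2 would be expected to oxidise the activated methylene or the trioxygenated ring. Acetoxylation of the C–H bond could compete with ring closure.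
- Comparison: mechanistically it is much less secure than the acid-catalysed dehydration of step 5, which needs no oxidant. Structurally it reaches the same compound and contributes nothing to unit 2.

Key step: step 8

## Route

Step 1
Reactants: 1 syringaldehyde (4-hydroxy-3,5-dimethoxybenzaldehyde); 2 methyl 4-fluorobenzoate
Product: 3 methyl 4-(4-formyl-2,6-dimethoxyphenoxy)benzoate
Conditions: K2CO3, DMSO, 130 °C, N2
Reagents that add atoms: none
Why: Nucleophilic aromatic substitution (addition–elimination); the para ester stabilises the Meisenheimer intermediate and fluoride is the best leaving group for this mechanism. The aldehyde has no α-hydrogen and should tolerate carbonate in DMSO.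

Step 2
Reactants: 3 methyl 4-(4-formyl-2,6-dimethoxyphenoxy)benzoate
Product: 5 methyl 4-(4-hydroxy-2,6-dimethoxyphenoxy)benzoate, via aryl formate 4 (not isolated)
Conditions: mCPBA, CH2Cl2, 0 °C → rt; then Et3N, MeOH, rt
Reagents that add atoms: mCPBA (3-chloroperoxybenzoic acid), OOC(=O)c1cccc(Cl)c1
Why: Baeyer–Villiger (Dakin-type) oxidation; the aryl ring with its para aryloxy donor should migrate in the Criegee intermediate, as in the related oxidation of 3,4,5-trialkoxybenzaldehydes. The labile aryl formate is cleaved by methanolysis, which cannot alter the methyl ester.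

Step 3
Reactants: 5 methyl 4-(4-hydroxy-2,6-dimethoxyphenoxy)benzoate
Product: 6 methyl 4-(3-acetyl-4-hydroxy-2,6-dimethoxyphenoxy)benzoate
Conditions: AcOH, BF3·OEt2, 85 °C; then aq. NaOAc
Reagents that add atoms: acetic acid, CC(=O)O
Why: Friedel–Crafts acetylation (O-acetylation and Fries shift are an equivalent path) ortho to the hydroxyl, driven by formation of the difluoroboron chelate of the ortho-hydroxy ketone. The two ortho positions are equivalent and are the only free positions of the electron-rich ring, and the benzoate ring is deactivated.

Step 4
Reactants: 6 methyl 4-(3-acetyl-4-hydroxy-2,6-dimethoxyphenoxy)benzoate; 7 4-(benzyloxy)benzoyl chloride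
Product: 9 methyl 4-(3-{3-[4-(benzyloxy)phenyl]-3-oxopropanoyl}-4-hydroxy-2,6-dimethoxyphenoxy)benzoate, via O-aroyl ester 8 (not isolated)
Conditions: KOt-Bu (1.05 equiv), THF, 0 °C, then 7; then KOt-Bu (2.2 equiv), rt → 50 °C; aq. HCl
Reagents that add atoms: none
Why: One-pot O-aroylation and Baker–Venkataraman rearrangement; the ketone enolate attacks the neighbouring aryl ester through a six-membered transition state and the stabilised diketonate drives the shift. The bulky, non-nucleophilic alkoxide should spare the remote methyl ester, which hydroxide would endanger.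

Step 5
Reactants: 9 methyl 4-(3-{3-[4-(benzyloxy)phenyl]-3-oxopropanoyl}-4-hydroxy-2,6-dimethoxyphenoxy)benzoate
Product: 10 methyl 4-({2-[4-(benzyloxy)phenyl]-5,7-dimethoxy-4-oxo-4H-chromen-6-yl}oxy)benzoate
Conditions: p-TsOH·H2O (cat.), toluene, reflux, Dean–Stark
Reagents that add atoms: none
Why: Acid-catalysed cyclodehydration; the only phenol adds to the distal aryl ketone (6-exo-trig) and the hemiketal loses water to the aromatic γ-pyrone. Catalytic sulfonic acid with water removal is mild enough for the benzyl ether and the methyl ester.

Step 6
Reactants: 10 methyl 4-({2-[4-(benzyloxy)phenyl]-5,7-dimethoxy-4-oxo-4H-chromen-6-yl}oxy)benzoate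
Product: 11 4-({2-[4-(benzyloxy)phenyl]-5,7-dimethoxy-4-oxo-4H-chromen-6-yl}oxy)benzoic acid
Conditions: LiOH·H2O, THF/MeOH/H2O, rt; then 1 M HCl
Reagents that add atoms: lithium hydroxide monohydrate, [Li+].[OH-].O
Why: Saponification of an unhindered methyl benzoate at room temperature; opening of the 2-arylchromone by hydroxide needs hot concentrated alkali, and any opened material would reclose on acidification.

Step 7
Reactants: 11 4-({2-[4-(benzyloxy)phenyl]-5,7-dimethoxy-4-oxo-4H-chromen-6-yl}oxy)benzoic acid
Product: 13 ethyl 3-[4-({2-[4-(benzyloxy)phenyl]-5,7-dimethoxy-4-oxo-4H-chromen-6-yl}oxy)phenyl]-3-oxopropanoate, via acyl imidazolide 12 (not isolated)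
Conditions: CDI, THF, rt; then KO2CCH2CO2Et, MgCl2, Et3N, MeCN, rt → 45 °C; aq. HCl
Reagents that add atoms: potassium ethyl malonate, CCOC(=O)CC(=O)[O-].[K+]
Why: Masamune–Brooks decarboxylative Claisen condensation; the magnesium enolate of the malonate half-ester is C-acylated by the imidazolide and loses CO2. The conditions are near neutral, so the γ-pyrone, benzyl ether and methyl ethers should be untouched.

Step 8
Reactants: 13 ethyl 3-[4-({2-[4-(benzyloxy)phenyl]-5,7-dimethoxy-4-oxo-4H-chromen-6-yl}oxy)phenyl]-3-oxopropanoate; 14 phloroglucinol (benzene-1,3,5-triol)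
Product: 16 2-[4-(benzyloxy)phenyl]-6-[4-(5,7-dihydroxy-4-oxo-4H-chromen-2-yl)phenoxy]-5,7-dimethoxy-4H-chromen-4-one, via acylphloroglucinol diketone 15 (not isolated)
Conditions: 14 (anhydrous, 3 equiv), neat melt (trace Ph2O), microwave, 240 °C, 5–10 min, N2 sweep
Reagents that add atoms: none
Why: On heating, 13 should lose ethanol to an aroylketene (or transesterify at a phenol oxygen and shift the acyl group to carbon in Fries fashion); a ring carbon of 14 attacks the former ester carbon, the future C4'', and diketone 15 results with the new C4a''–C4'' bond. An ortho hydroxyl of 15 then adds to the aryl ketone carbon C2'' in a 6-exo-trig closure and the hemiketal loses water, which forms O1''–C2'' and the pyranone of unit 2. The closest known reaction type is the Mentzer pyrone synthesis, the solvent-free thermal condensation of phloroglucinol with aroylacetates to 5,7-dihydroxyflavones. No stereocentre is formed. The step needs chromone-versus-coumarin selectivity: without acid the ketone carbonyl is not activated for Pechmann-type attack by the ring carbon, whereas the acylketene is electrophilic at the ester-derived carbon, so C-acylation comes first and the 2-arylchromone follows. Site selectivity is no issue because all three ring carbons and all three hydroxyls of 14 are equivalent, and chemoselectivity is secured because unit 1 of 13 has no free hydroxyl and its γ-pyrone carbonyl is a poor electrophile. Excess 14 should suppress a second acylation, and anhydrous 14 with a gas sweep limits hydrolysis and decarboxylation of 13 by the water set free.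

Step 9
Reactants: 16 2-[4-(benzyloxy)phenyl]-6-[4-(5,7-dihydroxy-4-oxo-4H-chromen-2-yl)phenoxy]-5,7-dimethoxy-4H-chromen-4-one
Product: 17 isocryptomerin, 6-[4-(5,7-dihydroxy-4-oxo-4H-chromen-2-yl)phenoxy]-5-hydroxy-2-(4-hydroxyphenyl)-7-methoxy-4H-chromen-4-one
Conditions: BCl3 (1 M in CH2Cl2, excess), C6HMe5, CH2Cl2, −78 °C → rt; then MeOH, H2O
Reagents that add atoms: none
Why: Lewis-acid ether cleavage; BCl3 chelates the C4 carbonyl and the peri 5-methoxy oxygen so that chloride removes that methyl group, while the unchelated 7-methoxy group should stay. The benzyl ether is cleaved at low temperature and pentamethylbenzene traps the benzyl cation by Friedel–Crafts alkylation before it can attack ring A of unit 2; no hot protic acid is present, so Wessely–Moser isomerisation is not expected.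

## Compound list

1 | syringaldehyde (4-hydroxy-3,5-dimethoxybenzaldehyde) | COc1cc(C=O)cc(OC)c1O | starting material
2 | methyl 4-fluorobenzoate | COC(=O)c1ccc(F)cc1 | starting material
3 | methyl 4-(4-formyl-2,6-dimethoxyphenoxy)benzoate | COC(=O)c1ccc(Oc2c(OC)cc(C=O)cc2OC)cc1 | intermediate
4 | methyl 4-[4-(formyloxy)-2,6-dimethoxyphenoxy]benzoate | COC(=O)c1ccc(Oc2c(OC)cc(OC=O)cc2OC)cc1 | intermediate
5 | methyl 4-(4-hydroxy-2,6-dimethoxyphenoxy)benzoate | COC(=O)c1ccc(Oc2c(OC)cc(O)cc2OC)cc1 | intermediate
6 | methyl 4-(3-acetyl-4-hydroxy-2,6-dimethoxyphenoxy)benzoate | COC(=O)c1ccc(Oc2c(OC)cc(O)c(C(C)=O)c2OC)cc1 | intermediate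
7 | 4-(benzyloxy)benzoyl chloride | O=C(Cl)c1ccc(OCc2ccccc2)cc1 | starting material
8 | 2-acetyl-3,5-dimethoxy-4-[4-(methoxycarbonyl)phenoxy]phenyl 4-(benzyloxy)benzoate | COC(=O)c1ccc(Oc2c(OC)cc(OC(=O)c3ccc(OCc4ccccc4)cc3)c(C(C)=O)c2OC)cc1 | intermediate
9 | methyl 4-(3-{3-[4-(benzyloxy)phenyl]-3-oxopropanoyl}-4-hydroxy-2,6-dimethoxyphenoxy)benzoate | COC(=O)c1ccc(Oc2c(OC)cc(O)c(C(=O)CC(=O)c3ccc(OCc4ccccc4)cc3)c2OC)cc1 | intermediate
10 | methyl 4-({2-[4-(benzyloxy)phenyl]-5,7-dimethoxy-4-oxo-4H-chromen-6-yl}oxy)benzoate | COC(=O)c1ccc(Oc2c(OC)cc3oc(-c4ccc(OCc5ccccc5)cc4)cc(=O)c3c2OC)cc1 | intermediate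
11 | 4-({2-[4-(benzyloxy)phenyl]-5,7-dimethoxy-4-oxo-4H-chromen-6-yl}oxy)benzoic acid | OC(=O)c1ccc(Oc2c(OC)cc3oc(-c4ccc(OCc5ccccc5)cc4)cc(=O)c3c2OC)cc1 | intermediate
12 | 2-[4-(benzyloxy)phenyl]-6-[4-(1H-imidazole-1-carbonyl)phenoxy]-5,7-dimethoxy-4H-chromen-4-one | O=C(c1ccc(Oc2c(OC)cc3oc(-c4ccc(OCc5ccccc5)cc4)cc(=O)c3c2OC)cc1)n1ccnc1 | intermediate
13 | ethyl 3-[4-({2-[4-(benzyloxy)phenyl]-5,7-dimethoxy-4-oxo-4H-chromen-6-yl}oxy)phenyl]-3-oxopropanoate | CCOC(=O)CC(=O)c1ccc(Oc2c(OC)cc3oc(-c4ccc(OCc5ccccc5)cc4)cc(=O)c3c2OC)cc1 | intermediate
14 | phloroglucinol (benzene-1,3,5-triol) | Oc1cc(O)cc(O)c1 | starting material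
15 | 1-[4-({2-[4-(benzyloxy)phenyl]-5,7-dimethoxy-4-oxo-4H-chromen-6-yl}oxy)phenyl]-3-(2,4,6-trihydroxyphenyl)propane-1,3-dione | COc1cc2oc(-c3ccc(OCc4ccccc4)cc3)cc(=O)c2c(OC)c1Oc1ccc(C(=O)CC(=O)c2c(O)cc(O)cc2O)cc1 | intermediate
16 | 2-[4-(benzyloxy)phenyl]-6-[4-(5,7-dihydroxy-4-oxo-4H-chromen-2-yl)phenoxy]-5,7-dimethoxy-4H-chromen-4-one | COc1cc2oc(-c3ccc(OCc4ccccc4)cc3)cc(=O)c2c(OC)c1Oc1ccc(-c2cc(=O)c3c(O)cc(O)cc3o2)cc1 | intermediate
17 | isocryptomerin | COc1cc2oc(-c3ccc(O)cc3)cc(=O)c2c(O)c1Oc1ccc(-c2cc(=O)c3c(O)cc(O)cc3o2)cc1 | target

## Step count and least certain steps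

Total step count: 9. Longest linear sequence: 9 steps (1 to 17); compounds 2, 7 and 14 enter as purchased partners.

**Step 8 (key step).** The most likely failures are:
- hydrolysis and decarboxylation of the β-keto ester to the aryl methyl ketone by the water that the cyclisation itself releases;
- thermal transfer of the benzyl group from the 4'-oxygen to the very nucleophilic triol;
- diversion to the 4-arylcoumarin if traces of acid are present.

Fallback, from 11 back to the route at 15 and then 16: the acid would be converted with oxalyl chloride and catalytic DMF in CH2Cl2 into 4-({2-[4-(benzyloxy)phenyl]-5,7-dimethoxy-4-oxo-4H-chromen-6-yl}oxy)benzoyl chloride F1. The tetralithium salt of 2',4',6'-trihydroxyacetophenone (LiN(SiMe3)2, THF, −78 °C) would be acylated by F1 at the enolate carbon to give 15, and 15 would be cyclised with catalytic H2SO4 in AcOH at 95 °C to 16. This forms C2''–C3'' in place of C4a''–C4'' and needs no high temperature.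

**Step 1.** The phenoxide of 1 is hindered on both sides and deactivated by the para formyl group, and 2 is only moderately activated. Slow substitution, with cleavage of the methyl ester by carbonate or phenoxide during long heating, is the likely failure. Fallback, from 1 back to 3: methyl 4-iodobenzoate would be oxidised with mCPBA and TsOH·H2O in MeCN in the presence of 1,3,5-trimethoxybenzene to [4-(methoxycarbonyl)phenyl](2,4,6-trimethoxyphenyl)iodonium tosylate F2. Metal-free O-arylation of 1 with F2 (K2CO3, MeCN, 55 °C) should transfer the electron-poor aryl group and give 3; this type of arylation tolerates hindered and acidic phenols.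

**Step 2.** Hydride migration in place of aryl migration in the Criegee intermediate would lead to the carboxylic acid, because the migrating ring has only a twisted aryloxy donor para to the formyl group. Over-oxidation of the electron-rich phenol by excess peracid is also possible. Fallback, from 2 back to 5: substitution of 2 with the more nucleophilic 4-bromo-2,6-dimethoxyphenol (K2CO3, DMSO) would give methyl 4-(4-bromo-2,6-dimethoxyphenoxy)benzoate F3. Miyaura borylation (B2pin2, PdCl2(dppf), KOAc, dioxane, 90 °C) would give methyl 4-[2,6-dimethoxy-4-(4,4,5,5-tetramethyl-1,3,2-dioxaborolan-2-yl)phenoxy]benzoate F4, and oxidation with NaBO3·4H2O in THF/H2O at rt would give 5. This route bypasses the aldehyde.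

**Step 9.** Possible failures are:
- C-benzylation of ring A of unit 2 if trapping of the benzyl cation is too slow;
- incomplete cleavage because boron chelates of the sparingly soluble polyphenol precipitate;
- slow loss of the 7-O-methyl group on long exposure.

Fallback, from 16 back to 17: hydrogenolysis (H2, Pd/C, THF/MeOH, rt) would remove the benzyl group as toluene without any cationic species and give 6-[4-(5,7-dihydroxy-4-oxo-4H-chromen-2-yl)phenoxy]-2-(4-hydroxyphenyl)-5,7-dimethoxy-4H-chromen-4-one F5. Chelation-controlled cleavage of the peri 5-methoxy group of F5 with AlCl3 in MeCN at 60 °C, a better solvent for polyhydroxyflavones, would then give 17.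

## Further compounds

F1 | step 8 | 4-({2-[4-(benzyloxy)phenyl]-5,7-dimethoxy-4-oxo-4H-chromen-6-yl}oxy)benzoyl chloride | O=C(Cl)c1ccc(Oc2c(OC)cc3oc(-c4ccc(OCc5ccccc5)cc4)cc(=O)c3c2OC)cc1
F2 | step 1 | [4-(methoxycarbonyl)phenyl](2,4,6-trimethoxyphenyl)iodonium tosylate | COC(=O)c1ccc([I+]c2c(OC)cc(OC)cc2OC)cc1.Cc1ccc(S(=O)(=O)[O-])cc1
F3 | step 2 | methyl 4-(4-bromo-2,6-dimethoxyphenoxy)benzoate | COC(=O)c1ccc(Oc2c(OC)cc(Br)cc2OC)cc1
F4 | step 2 | methyl 4-[2,6-dimethoxy-4-(4,4,5,5-tetramethyl-1,3,2-dioxaborolan-2-yl)phenoxy]benzoate | COC(=O)c1ccc(Oc2c(OC)cc(B3OC(C)(C)C(C)(C)O3)cc2OC)cc1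
F5 | step 9 | 6-[4-(5,7-dihydroxy-4-oxo-4H-chromen-2-yl)phenoxy]-2-(4-hydroxyphenyl)-5,7-dimethoxy-4H-chromen-4-one | COc1cc2oc(-c3ccc(O)cc3)cc(=O)c2c(OC)c1Oc1ccc(-c2cc(=O)c3c(O)cc(O)cc3o2)cc1
A1 | alternative 1 | 5-(benzyloxy)-2-(ethynyloxy)-1,3-dimethoxybenzene | C#COc1c(OC)cc(OCc2ccccc2)cc1OC
A2 | alternative 1 | methyl coumalate (methyl 2-oxo-2H-pyran-5-carboxylate) | COC(=O)C1=COC(=O)C=C1
A3 | alternative 1 | methyl 4-[4-(benzyloxy)-2,6-dimethoxyphenoxy]benzoate | COC(=O)c1ccc(Oc2c(OC)cc(OCc3ccccc3)cc2OC)cc1
A4 | alternative 2 | 1-[2,4-bis(benzyloxy)-6-hydroxyphenyl]ethan-1-one | CC(=O)c1c(O)cc(OCc2ccccc2)cc1OCc1ccccc1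
A5 | alternative 2 | 2-acetyl-3,5-bis(benzyloxy)phenyl 4-(3-acetyl-4-{[4-(benzyloxy)benzoyl]oxy}-2,6-dimethoxyphenoxy)benzoate | CC(=O)c1c(OC(=O)c2ccc(OCc3ccccc3)cc2)cc(OC)c(Oc2ccc(C(=O)Oc3cc(OCc4ccccc4)cc(OCc4ccccc4)c3C(C)=O)cc2)c1OC
A6 | alternative 2 | methyl-ether-protected bis(1,3-diketone), 1-[4-(benzyloxy)phenyl]-3-{3-[4-(3-{2,4-bis(benzyloxy)-6-hydroxyphenyl}-3-oxopropanoyl)phenoxy]-6-hydroxy-2,4-dimethoxyphenyl}propane-1,3-dione | COc1cc(O)c(C(=O)CC(=O)c2ccc(OCc3ccccc3)cc2)c(OC)c1Oc1ccc(C(=O)CC(=O)c2c(O)cc(OCc3ccccc3)cc2OCc2ccccc2)cc1
A7 | alternative 3 | methyl 4-(3-{3-[4-(benzyloxy)phenyl]-3-oxopropanoyl}-2,6-dimethoxyphenoxy)benzoate | COC(=O)c1ccc(Oc2c(OC)ccc(C(=O)CC(=O)c3ccc(OCc4ccccc4)cc3)c2OC)cc1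
A8 | alternative 3 | methyl 4-({2-[4-(benzyloxy)phenyl]-5,7-dimethoxy-4-oxo-4H-chromen-6-yl}oxy)benzoate (identical with 10) | COC(=O)c1ccc(Oc2c(OC)cc3oc(-c4ccc(OCc5ccccc5)cc4)cc(=O)c3c2OC)cc1
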